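**Plan**
1. Labels: ring A is the hexasubstituted ring (C1 ethylene bridge; C2, C4, C6 4-hydroxybenzyl; C3 OH; C5 OMe). Ring B carries the bridge at C1', OH at C3' and the 4-hydroxybenzyl group at C6'.
2. Enabling feature: the C3' oxygen of ring B lies para to C6' and meta to C1'. This is the pattern a 2-siloxybuta-1,3-diene leaves when it adds across an ynone whose carbonyl carbon later becomes the C6' benzylic CH2.
3. Retrosynthesis: the C6' CH2 comes from an aroyl C=O and all phenols from benzyl ethers. Ring B is cut at C1'–C2' and C5'–C6', the ynone at its alkyne–carbonyl bond, and the alkyne carbon is traced to a propanal. Ring A is cut at its three aryl–CH2 bonds.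
4. Forward: ring A comes from 3-(3,5-dimethoxyphenyl)propanoic acid, is desymmetrised by mono-demethylation, receives its three aryl-CH2 groups one at a time in three Friedel–Crafts steps (C6, then C2, then C4) and is capped on oxygen. The side chain is converted into the butynyl aryl ketone, ring B is closed last and aromatised, and one hydrogenation ends the route.
5. Stereochemistry: bleochrin B has no stereocentre and no stereogenic double bond. Only regiochemistry needs control: OH versus OMe on ring A by mono-demethylation, and the ring B pattern by the para orientation of the cycloaddition.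

Key step: step 10

Assumption: the trimethylsilyl enol ether 14 is too labile for chromatography and is carried forward as the residue left after evaporating solvent and excess diene.

**Step 1**
Reactants: 1 3-(3,5-dimethoxyphenyl)propanoic acid
Product: 2 3-(3-hydroxy-5-methoxyphenyl)propanoic acid
Conditions: NaSEt (4 equiv), DMF, 140 °C; then aq. HCl
Reagents that add atoms: none
Why: Thiolate SN2 O-demethylation of an aryl methyl ether should stop after one methyl group, because the phenoxide then present makes the second aryloxide a far poorer leaving group, while the carboxylate is inert.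

**Step 2**
Reactants: 2 3-(3-hydroxy-5-methoxyphenyl)propanoic acid
Product: 3 methyl 3-(3-hydroxy-5-methoxyphenyl)propanoate
Conditions: MeOH, H2SO4 (cat.), reflux
Reagents that add atoms: methanol, CO
Why: Fischer esterification in excess methanol should convert the acid cleanly and leave the phenol and aryl methyl ether untouched.

**Step 3**
Reactants: 3 methyl 3-(3-hydroxy-5-methoxyphenyl)propanoate; 4 4-(benzyloxy)benzyl alcohol
Product: 5 methyl 3-{2-[4-(benzyloxy)benzyl]-5-hydroxy-3-methoxyphenyl}propanoate
Conditions: 3 (1.2 equiv), 4 (1.0 equiv, slow addition), Sc(OTf)3 (5 mol %), MeNO2, rt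
Reagents that add atoms: none
Why: In this Friedel–Crafts benzylation the Lewis acid ionises 4 to a para-alkoxy-stabilised benzylic cation that should attack C6, the ring carbon para to the free hydroxyl and ortho to the methoxy group, while the limiting amount of 4 holds the reaction at one benzyl group; a minor isomer benzylated at C2 would converge on 6 in step 4.

**Step 4**
Reactants: 5 methyl 3-{2-[4-(benzyloxy)benzyl]-5-hydroxy-3-methoxyphenyl}propanoate; 4 4-(benzyloxy)benzyl alcohol
Product: 6 methyl 3-{2,6-bis[4-(benzyloxy)benzyl]-3-hydroxy-5-methoxyphenyl}propanoate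
Conditions: 4 (1.1 equiv, slow addition), Sc(OTf)3 (10 mol %), MeNO2, 40 °C
Reagents that add atoms: none
Why: A second Friedel–Crafts benzylation should favour C2, which is ortho to the hydroxyl and para to the methoxy group and so more activated than C4 between the two oxygens; material benzylated at C4 instead is not lost, since step 5 fills whichever position remains.

**Step 5**
Reactants: 6 methyl 3-{2,6-bis[4-(benzyloxy)benzyl]-3-hydroxy-5-methoxyphenyl}propanoate; 4 4-(benzyloxy)benzyl alcohol
Product: 7 methyl 3-{2,4,6-tris[4-(benzyloxy)benzyl]-3-hydroxy-5-methoxyphenyl}propanoate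
Conditions: 4 (1.3 equiv, slow addition), Sc(OTf)3 (10 mol %), MeNO2, 60 °C
Reagents that add atoms: none
Why: The third Friedel–Crafts benzylation has a single free ring position left, C4, ortho to both oxygen substituents and flanked only by them, so regiochemistry is not in question and a slight excess of 4 should complete the hexasubstituted ring A.

**Step 6**
Reactants: 7 methyl 3-{2,4,6-tris[4-(benzyloxy)benzyl]-3-hydroxy-5-methoxyphenyl}propanoate
Product: 8 methyl 3-{3-(benzyloxy)-2,4,6-tris[4-(benzyloxy)benzyl]-5-methoxyphenyl}propanoate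
Conditions: BnBr (1.5 equiv), K2CO3, DMF, 60 °C
Reagents that add atoms: benzyl bromide, BrCc1ccccc1
Why: Williamson etherification of the phenoxide with a reactive benzylic bromide in a dipolar aprotic solvent should work even on a phenol flanked by two ortho substituents, and the methyl ester survives anhydrous carbonate.

**Step 7**
Reactants: 8 methyl 3-{3-(benzyloxy)-2,4,6-tris[4-(benzyloxy)benzyl]-5-methoxyphenyl}propanoate
Product: 9 3-{3-(benzyloxy)-2,4,6-tris[4-(benzyloxy)benzyl]-5-methoxyphenyl}propanal
Conditions: i-Bu2AlH (1.1 equiv), CH2Cl2, −78 °C; MeOH, then aq. potassium sodium tartrate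
Reagents that add atoms: none
Why: Partial reduction of a methyl ester by i-Bu2AlH should stop at the aldehyde stage because the tetrahedral aluminium hemiacetal persists at −78 °C and collapses only on work-up.

**Step 8**
Reactants: 9 3-{3-(benzyloxy)-2,4,6-tris[4-(benzyloxy)benzyl]-5-methoxyphenyl}propanal
Product: 10 1-(benzyloxy)-2,4,6-tris[4-(benzyloxy)benzyl]-3-(but-3-yn-1-yl)-5-methoxybenzene
Conditions: dimethyl (1-diazo-2-oxopropyl)phosphonate (1.3 equiv), K2CO3, MeOH–THF, 0 °C to rt
Reagents that add atoms: dimethyl (1-diazo-2-oxopropyl)phosphonate, CC(=O)C(=[N+]=[N-])P(=O)(OC)OC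
Why: The Seyferth–Gilbert homologation in its Ohira–Bestmann form should turn the unhindered aldehyde into the terminal alkyne via the diazoalkene and a 1,2-hydride shift of the alkylidene carbene, under base mild enough for all ethers.

**Step 9**
Reactants: 10 1-(benzyloxy)-2,4,6-tris[4-(benzyloxy)benzyl]-3-(but-3-yn-1-yl)-5-methoxybenzene; 11 4-(benzyloxy)benzoyl chloride
Product: 12 1-[4-(benzyloxy)phenyl]-5-{3-(benzyloxy)-2,4,6-tris[4-(benzyloxy)benzyl]-5-methoxyphenyl}pent-2-yn-1-one
Conditions: 11 (1.3 equiv), PdCl2(PPh3)2 (2 mol %), CuI (4 mol %), Et3N, THF, rt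
Reagents that add atoms: none
Why: In this acyl Sonogashira coupling the aroyl chloride adds oxidatively to zerovalent palladium, the copper acetylide of 10 transmetalates and reductive elimination should give the ynone at room temperature without touching the benzyl ethers.

**Step 10**
Reactants: 12 1-[4-(benzyloxy)phenyl]-5-{3-(benzyloxy)-2,4,6-tris[4-(benzyloxy)benzyl]-5-methoxyphenyl}pent-2-yn-1-one; 13 2-(trimethylsilyloxy)buta-1,3-diene
Product: 14 [4-(benzyloxy)phenyl][2-(2-{3-(benzyloxy)-2,4,6-tris[4-(benzyloxy)benzyl]-5-methoxyphenyl}ethyl)-4-(trimethylsilyloxy)cyclohexa-1,4-dien-1-yl]methanone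
Conditions: 13 (5 equiv), BHT (cat.), toluene, 140 °C, sealed tube; evaporation of volatiles
Reagents that add atoms: none
Why: The electron-rich diene 13 and the electron-poor ynone 12 should combine in a concerted, asynchronous [4+2] cycloaddition of normal electron demand, the closest known reaction type being the thermal Diels–Alder reaction of 2-silyloxybuta-1,3-dienes with acetylenic ketones. Ring B closes as a six-membered carbocycle in an intermolecular [4+2] mode, the two sigma bonds C1'–C2' and C5'–C6' forming suprafacially on both partners. No stereocentre arises, since the cyclohexa-1,4-diene contains only sp2 carbons and CH2 groups. The step needs regioselectivity, and the polarisation of both partners secures it: the diene CH2 terminus next to the siloxy carbon has the largest HOMO coefficient and the ynone carbon beta to the carbonyl (the future C1') the largest LUMO coefficient, so the siloxy carbon ends para to the aroyl-bearing carbon and meta to the chain carbon. Chemoselectivity follows from the ynone being the only electron-poor pi system in 12, with the crowded ring A held two CH2 groups away from the reacting alkyne and the benzyl ethers inert at this temperature.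

**Step 11**
Reactants: 14 [4-(benzyloxy)phenyl][2-(2-{3-(benzyloxy)-2,4,6-tris[4-(benzyloxy)benzyl]-5-methoxyphenyl}ethyl)-4-(trimethylsilyloxy)cyclohexa-1,4-dien-1-yl]methanone
Product: 16 [4-(benzyloxy)phenyl][2-(2-{3-(benzyloxy)-2,4,6-tris[4-(benzyloxy)benzyl]-5-methoxyphenyl}ethyl)-4-hydroxyphenyl]methanone, via aryl trimethylsilyl ether 15 (not isolated)
Conditions: DDQ (1.1 equiv), toluene, 0 °C to rt; then K2CO3 (cat.), MeOH–THF, rt
Reagents that add atoms: none
Why: DDQ dehydrogenation of a cyclohexa-1,4-diene (hydride abstraction from a doubly allylic CH2, then proton loss) is driven by aromatisation and should be far faster at 0 °C than attack on the diarylmethane CH2 groups or benzyl ethers, after which methanolysis removes the labile aryl silyl group.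

**Step 12**
Reactants: 16 [4-(benzyloxy)phenyl][2-(2-{3-(benzyloxy)-2,4,6-tris[4-(benzyloxy)benzyl]-5-methoxyphenyl}ethyl)-4-hydroxyphenyl]methanone
Product: 17 bleochrin B
Conditions: H2 (4 bar), 10% Pd/C, THF–MeOH–AcOH, 40 °C
Reagents that add atoms: none
Why: Palladium-catalysed hydrogenolysis should cleave all five O-benzyl ethers and, in the acidic medium, reduce the diaryl ketone through the diarylmethanol, whose benzylic C–O bond is activated by two para-oxygenated rings, to the C6' CH2 group, leaving the aryl methyl ether and the diarylmethane C–C bonds intact.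

**Compound list**
1 | 3-(3,5-dimethoxyphenyl)propanoic acid | COc1cc(CCC(=O)O)cc(OC)c1 | starting material
2 | 3-(3-hydroxy-5-methoxyphenyl)propanoic acid | COc1cc(O)cc(CCC(=O)O)c1 | intermediate
3 | methyl 3-(3-hydroxy-5-methoxyphenyl)propanoate | COC(=O)CCc1cc(O)cc(OC)c1 | intermediate
4 | 4-(benzyloxy)benzyl alcohol | OCc1ccc(OCc2ccccc2)cc1 | starting material
5 | methyl 3-{2-[4-(benzyloxy)benzyl]-5-hydroxy-3-methoxyphenyl}propanoate | COC(=O)CCc1cc(O)cc(OC)c1Cc1ccc(OCc2ccccc2)cc1 | intermediate
6 | methyl 3-{2,6-bis[4-(benzyloxy)benzyl]-3-hydroxy-5-methoxyphenyl}propanoate | COC(=O)CCc1c(Cc2ccc(OCc3ccccc3)cc2)c(O)cc(OC)c1Cc1ccc(OCc2ccccc2)cc1 | intermediate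
7 | methyl 3-{2,4,6-tris[4-(benzyloxy)benzyl]-3-hydroxy-5-methoxyphenyl}propanoate | COC(=O)CCc1c(Cc2ccc(OCc3ccccc3)cc2)c(O)c(Cc2ccc(OCc3ccccc3)cc2)c(OC)c1Cc1ccc(OCc2ccccc2)cc1 | intermediate
8 | methyl 3-{3-(benzyloxy)-2,4,6-tris[4-(benzyloxy)benzyl]-5-methoxyphenyl}propanoate | COC(=O)CCc1c(Cc2ccc(OCc3ccccc3)cc2)c(OCc2ccccc2)c(Cc2ccc(OCc3ccccc3)cc2)c(OC)c1Cc1ccc(OCc2ccccc2)cc1 | intermediate
9 | 3-{3-(benzyloxy)-2,4,6-tris[4-(benzyloxy)benzyl]-5-methoxyphenyl}propanal | O=CCCc1c(Cc2ccc(OCc3ccccc3)cc2)c(OCc2ccccc2)c(Cc2ccc(OCc3ccccc3)cc2)c(OC)c1Cc1ccc(OCc2ccccc2)cc1 | intermediate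
10 | 1-(benzyloxy)-2,4,6-tris[4-(benzyloxy)benzyl]-3-(but-3-yn-1-yl)-5-methoxybenzene | C#CCCc1c(Cc2ccc(OCc3ccccc3)cc2)c(OCc2ccccc2)c(Cc2ccc(OCc3ccccc3)cc2)c(OC)c1Cc1ccc(OCc2ccccc2)cc1 | intermediate
11 | 4-(benzyloxy)benzoyl chloride | O=C(Cl)c1ccc(OCc2ccccc2)cc1 | starting material
12 | 1-[4-(benzyloxy)phenyl]-5-{3-(benzyloxy)-2,4,6-tris[4-(benzyloxy)benzyl]-5-methoxyphenyl}pent-2-yn-1-one | COc1c(Cc2ccc(OCc3ccccc3)cc2)c(OCc2ccccc2)c(Cc2ccc(OCc3ccccc3)cc2)c(CCC#CC(=O)c2ccc(OCc3ccccc3)cc2)c1Cc1ccc(OCc2ccccc2)cc1 | intermediate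
13 | 2-(trimethylsilyloxy)buta-1,3-diene | C=CC(=C)O[Si](C)(C)C | starting material
14 | [4-(benzyloxy)phenyl][2-(2-{3-(benzyloxy)-2,4,6-tris[4-(benzyloxy)benzyl]-5-methoxyphenyl}ethyl)-4-(trimethylsilyloxy)cyclohexa-1,4-dien-1-yl]methanone | COc1c(Cc2ccc(OCc3ccccc3)cc2)c(OCc2ccccc2)c(Cc2ccc(OCc3ccccc3)cc2)c(CCC2=C(C(=O)c3ccc(OCc4ccccc4)cc3)CC=C(O[Si](C)(C)C)C2)c1Cc1ccc(OCc2ccccc2)cc1 | intermediate
15 | [4-(benzyloxy)phenyl][2-(2-{3-(benzyloxy)-2,4,6-tris[4-(benzyloxy)benzyl]-5-methoxyphenyl}ethyl)-4-(trimethylsilyloxy)phenyl]methanone | COc1c(Cc2ccc(OCc3ccccc3)cc2)c(OCc2ccccc2)c(Cc2ccc(OCc3ccccc3)cc2)c(CCc2cc(O[Si](C)(C)C)ccc2C(=O)c2ccc(OCc3ccccc3)cc2)c1Cc1ccc(OCc2ccccc2)cc1 | intermediate (not isolated)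
16 | [4-(benzyloxy)phenyl][2-(2-{3-(benzyloxy)-2,4,6-tris[4-(benzyloxy)benzyl]-5-methoxyphenyl}ethyl)-4-hydroxyphenyl]methanone | COc1c(Cc2ccc(OCc3ccccc3)cc2)c(OCc2ccccc2)c(Cc2ccc(OCc3ccccc3)cc2)c(CCc2cc(O)ccc2C(=O)c2ccc(OCc3ccccc3)cc2)c1Cc1ccc(OCc2ccccc2)cc1 | intermediate
17 | bleochrin B, 3-{2-[3-hydroxy-2,4,6-tris(4-hydroxybenzyl)-5-methoxyphenyl]ethyl}-4-(4-hydroxybenzyl)phenol | COc1c(Cc2ccc(O)cc2)c(O)c(Cc2ccc(O)cc2)c(CCc2cc(O)ccc2Cc2ccc(O)cc2)c1Cc1ccc(O)cc1 | target

**Step count**
Total steps: 12. Longest linear sequence: 12 steps (1 to 17).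

**Steps most likely to fail**

Step 3 (first Friedel–Crafts benzylation; steps 4 and 5 share the risk). The alkylation may not stop cleanly after one benzyl group, and the benzylic cation may condense with the pendant 4-benzyloxyphenyl rings or with further alcohol. The acid may also strip benzyl ethers as the ring grows more crowded. The fallback makes the three aryl–CH2 bonds by cross-coupling. Setting out from 3, O-benzylation (BnBr, K2CO3, DMF) would give methyl 3-[3-(benzyloxy)-5-methoxyphenyl]propanoate F1. Exhaustive bromination with NBS (3.3 equiv, MeCN) at the three doubly activated positions would give methyl 3-[3-(benzyloxy)-2,4,6-tribromo-5-methoxyphenyl]propanoate F2. A threefold Negishi coupling of F2 with [4-(benzyloxy)benzyl]zinc chloride F3 (from commercial 4-(benzyloxy)benzyl chloride, Zn dust and LiCl in THF) under Pd(OAc)2/SPhos would then deliver 8, where the route is rejoined; steps 4 to 6 are then not needed.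

Step 10 (cycloaddition). The beta-alkyl ynone may react too slowly with the only moderately nucleophilic diene, so that thermal oligomerisation or desilylation of the diene wins, or the para orientation may erode at the temperature required. The fallback uses a more reactive, doubly donor-substituted diene whose adduct aromatises by elimination and needs no oxidant. Setting out from 12, heating with (E)-1-methoxy-3-(trimethylsilyloxy)buta-1,3-diene (toluene, 90–110 °C) would form the same two ring bonds with the same orientation and give racemic [4-(benzyloxy)phenyl][2-(2-{3-(benzyloxy)-2,4,6-tris[4-(benzyloxy)benzyl]-5-methoxyphenyl}ethyl)-6-methoxy-4-(trimethylsilyloxy)cyclohexa-1,4-dien-1-yl]methanone F4. Dilute HCl in THF would then cleave the silyl enol ether and expel methanol to give phenol 16 directly, where the route is rejoined.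

Step 12 (global hydrogenation). Once the phenols are unveiled, the doubly para-oxygenated diaryl ketone may resist hydrogenation, so the reduction could stop at the ketone or the carbinol while debenzylation runs to completion. The fallback separates deoxygenation from deprotection. Setting out from 16, ionic hydrogenation with Et3SiH and BF3·OEt2 (CH2Cl2–MeCN, 0 °C to rt) would reduce the carbonyl through the stabilised diarylmethyl cation to give 4-[4-(benzyloxy)benzyl]-3-(2-{3-(benzyloxy)-2,4,6-tris[4-(benzyloxy)benzyl]-5-methoxyphenyl}ethyl)phenol F5. Plain hydrogenolysis (H2, Pd/C, THF–MeOH) would then remove only the five benzyl groups and arrive at 17.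

**Further compounds**
F1 | step 3 | methyl 3-[3-(benzyloxy)-5-methoxyphenyl]propanoate | COC(=O)CCc1cc(OC)cc(OCc2ccccc2)c1
F2 | step 3 | methyl 3-[3-(benzyloxy)-2,4,6-tribromo-5-methoxyphenyl]propanoate | COC(=O)CCc1c(Br)c(OCc2ccccc2)c(Br)c(OC)c1Br
F3 | step 3 | [4-(benzyloxy)benzyl]zinc chloride | Cl[Zn]Cc1ccc(OCc2ccccc2)cc1
F4 | step 10 | [4-(benzyloxy)phenyl][2-(2-{3-(benzyloxy)-2,4,6-tris[4-(benzyloxy)benzyl]-5-methoxyphenyl}ethyl)-6-methoxy-4-(trimethylsilyloxy)cyclohexa-1,4-dien-1-yl]methanone (racemic) | COc1c(Cc2ccc(OCc3ccccc3)cc2)c(OCc2ccccc2)c(Cc2ccc(OCc3ccccc3)cc2)c(CCC2=C(C(=O)c3ccc(OCc4ccccc4)cc3)C(OC)C=C(O[Si](C)(C)C)C2)c1Cc1ccc(OCc2ccccc2)cc1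
F5 | step 12 | 4-[4-(benzyloxy)benzyl]-3-(2-{3-(benzyloxy)-2,4,6-tris[4-(benzyloxy)benzyl]-5-methoxyphenyl}ethyl)phenol | COc1c(Cc2ccc(OCc3ccccc3)cc2)c(OCc2ccccc2)c(Cc2ccc(OCc3ccccc3)cc2)c(CCc2cc(O)ccc2Cc2ccc(OCc3ccccc3)cc2)c1Cc1ccc(OCc2ccccc2)cc1
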